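**Plan**

1. Retrosynthetic cuts: (a) the CH2–CH2 bond between the side-chain carbon on C2 and the benzylic carbon; (b) the C5–H and C8–H bonds and the C6–O/C7–O bonds, back to an enone ketal; (c) the ketal C5–OMe and C8–OMe bonds, back to 5,8-dimethoxy-2-methylchromone; (d) C2–C3 and O1–C2 of the pyranone, back to an o-hydroxyacetophenone and ethyl acetate.
2. Enabling feature: in ring A (C4a, C5, C6, C7, C8, C8a) the oxygens on C5 and C8 stand para to each other, so the tetrol ring is a reduced and dihydroxylated hydroquinone ring and can be reached from the aromatic dimethyl ether by dearomatisation at exactly these two carbons.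
3. Forward order: the pyranone ring is closed first (step 1); ring A is dearomatised to the bisketal at the anode (step 2); the arylethyl chain is joined by benzylation of the 2-methyl anion (step 4); ring A is then oxygenated and reduced without further ring construction.
4. Stereochemistry: a catalytic asymmetric nucleophilic epoxidation of C6=C7 is the only enantioselective event. C5 follows from hydride attack anti to the oxirane and a Mitsunobu inversion, C6 is inverted by internal benzoate delivery (5,6-cis, 6,7-trans), and C8 comes from hydride directed by the C7 hydroxyl (7,8-trans).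

Key step: step 2

Assumption: 1 and 7 are treated as purchasable, and N-benzylcinchonidinium chloride is taken to give the (6S,7R) epoxide in step 6; if the sense of induction is the opposite, its pseudoenantiomer N-benzylcinchoninium chloride takes its place.

**Route**

Step 1
Reactants: 1 1-(2-hydroxy-3,6-dimethoxyphenyl)ethanone; 2 ethyl acetate
Product: 4 5,8-dimethoxy-2-methyl-4H-chromen-4-one, via β-diketone 3 (not isolated)
Conditions: NaH (4 equiv), EtOAc (excess), THF, reflux; then conc. HCl, AcOH, 90 °C
Reagents that add atoms: ethyl acetate CCOC(C)=O (compound 2)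
Why: Claisen condensation of the acetophenone dianion with ethyl acetate gives the 1,3-diketone, and acid-catalysed cyclodehydration (phenol oxygen onto the terminal ketone, then loss of water) closes the pyranone as in the classical 2-methylchromone synthesis.

Step 2
Reactants: 4 5,8-dimethoxy-2-methyl-4H-chromen-4-one; 5 methanol
Product: 6 5,5,8,8-tetramethoxy-2-methyl-5,8-dihydro-4H-chromen-4-one
Conditions: Pt anode, Pt cathode, undivided cell, constant current (about 2 F/mol), 1% KOH in MeOH, 0 °C
Reagents that add atoms: methanol CO (compound 5)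
Why: The 5,8-dimethoxy ring gives up two electrons at the anode, one at a time, and the radical cation and cation are trapped by methoxide at the two ipso carbons C5 and C8, so that two C–O bonds form and the arene becomes a cyclohexa-1,4-diene bis(dimethyl ketal) while hydrogen is evolved at the cathode. The closest known reaction type is the anodic methoxylation of 1,4-dimethoxyarenes to quinone bisketals in methanolic KOH. No ring is closed and no stereocentre is created, since C5 and C8 each carry two identical methoxy groups. The step needs oxidation of ring A in preference to the pyranone and attack at the ipso carbons in preference to C6 and C7; the first follows from the two para-disposed methoxy donors, which make this ring the most easily oxidised part of the molecule, the second from the positive charge being largest at the oxygen-bearing carbons. Dilute base and low temperature are chosen so that methoxide does not open the pyranone by addition at C2, and the charge is limited so that the isolated C6=C7 alkene of the product is not oxidised further.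

Step 3
Reactants: 7 [3-(benzyloxy)-4-methoxyphenyl]methanol
Product: 8 2-(benzyloxy)-4-(bromomethyl)-1-methoxybenzene
Conditions: PBr3, Et2O, 0 °C
Reagents that add atoms: phosphorus tribromide BrP(Br)Br
Why: Bromination of a benzylic alcohol with PBr3 (SN2 displacement of the phosphite leaving group by bromide) leaves both aryl ethers intact.

Step 4
Reactants: 6 quinone bisketal; 8 protected isovanillyl bromide
Product: 9 2-{2-[3-(benzyloxy)-4-methoxyphenyl]ethyl}-5,5,8,8-tetramethoxy-5,8-dihydro-4H-chromen-4-one
Conditions: LiN(SiMe3)2, THF, −78 °C; then 8, −78 → −30 °C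
Reagents that add atoms: none
Why: Vinylogous deprotonation of the 2-methyl group of the 4-pyranone gives an extended dienolate that is benzylated at the exocyclic carbon (lateral alkylation of 2-methylchromones); the bisketal offers no other acidic or electrophilic site, and the side-chain arene enters only now because its dialkoxybenzene ring would itself be oxidised in step 2.

Step 5
Reactants: 9 side-chain-bearing bisketal
Product: 10 2-{2-[3-(benzyloxy)-4-methoxyphenyl]ethyl}-8,8-dimethoxy-4H-chromene-4,5(8H)-dione
Conditions: AcOH/H2O/acetone, 0 °C → rt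
Reagents that add atoms: water O
Why: Regioselective monohydrolysis of a quinone bisketal runs through the better stabilised oxocarbenium ion, here the one at C5 to which O1 donates through C8a=C4a, whereas a C8 ion would sit next to the electron-poor carbon β to the C4 carbonyl, so the C8 ketal survives and the two carbonyl positions stay distinguishable.

Step 6
Reactants: 10 quinone monoketal (C5 ketone, C8 dimethyl ketal)
Product: 11 (6S,7R)-2-{2-[3-(benzyloxy)-4-methoxyphenyl]ethyl}-6,7-epoxy-8,8-dimethoxy-7,8-dihydro-4H-chromene-4,5(6H)-dione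
Conditions: N-benzylcinchonidinium chloride (10 mol%), t-BuOOH, aq. NaOH, toluene, 0 °C
Reagents that add atoms: tert-butyl hydroperoxide CC(C)(C)OO
Why: Weitz–Scheffer nucleophilic epoxidation under chiral phase-transfer catalysis, as known for quinone monoketals: the ion-paired tert-butylperoxide adds to C7 (β to the C5 ketone, the only accessible electrophilic alkene carbon) on one enantiotopic face and the enolate closes onto oxygen, which sets C6 and C7 together under catalyst control.

Step 7
Reactants: 11 (6S,7R)-epoxy ketone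
Product: 12 (5R,6R,7R)-2-{2-[3-(benzyloxy)-4-methoxyphenyl]ethyl}-6,7-epoxy-5-hydroxy-8,8-dimethoxy-5,6,7,8-tetrahydro-4H-chromen-4-one (hydroxyl cis to the oxirane oxygen)
Conditions: NaBH4, CeCl3·7H2O, MeOH, −78 °C
Reagents that add atoms: none
Why: Luche 1,2-reduction takes the oxirane-activated C5 ketone in preference to the vinylogous-ester C4 carbonyl, and hydride is expected to add from the face opposite the oxirane oxygen (steric and Felkin–Anh preference, as in additions to quinone monoketal epoxides), which places the C5 hydroxyl cis to the epoxide.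

Step 8
Reactants: 12 cis-epoxy alcohol
Product: 13 (5S,6R,7R)-2-{2-[3-(benzyloxy)-4-methoxyphenyl]ethyl}-6,7-epoxy-8,8-dimethoxy-4-oxo-5,6,7,8-tetrahydro-4H-chromen-5-yl benzoate (benzoate trans to the oxirane oxygen)
Conditions: PPh3, diisopropyl azodicarboxylate (DIAD), PhCO2H, THF, 0 °C → rt
Reagents that add atoms: benzoic acid O=C(O)c1ccccc1
Why: Mitsunobu inversion: benzoate displaces the alkoxyphosphonium group at C5 by SN2 from the open face away from the oxirane, which gives the 5S configuration of the target and at the same time places an acyloxy group trans to the epoxide as an internal nucleophile.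

Step 9
Reactants: 13 trans-epoxy benzoate
Product: 15 (5S,6S,7R)-2-{2-[3-(benzyloxy)-4-methoxyphenyl]ethyl}-5,7-dihydroxy-4,8-dioxo-5,6,7,8-tetrahydro-4H-chromen-6-yl benzoate, via hydroxy benzoate ketal 14 (not isolated)
Conditions: CF3CO2H/CH2Cl2 (1:3), 0 °C; then H2O, 0 °C → rt
Reagents that add atoms: water O
Why: Neighbouring-group participation in acid-promoted epoxide opening: the benzoate carbonyl oxygen attacks C6 of the protonated oxirane anti to the breaking C6–O bond (cis-fused 1,3-dioxolan-2-ylium ion), which inverts C6 to 6S and leaves the oxirane oxygen on C7 with full regiocontrol; water then opens the cation to the hydroxy ester, expected to carry the acyl group on O6 with the C5 hydroxyl hydrogen-bonded to the C4 carbonyl, and the same aqueous acid hydrolyses the C8 ketal to the ketone.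

Step 10
Reactants: 15 α-hydroxy ketone benzoate
Product: 16 (5S,6S,7S,8S)-2-{2-[3-(benzyloxy)-4-methoxyphenyl]ethyl}-5,7,8-trihydroxy-4-oxo-5,6,7,8-tetrahydro-4H-chromen-6-yl benzoate
Conditions: Me4NBH(OAc)3, MeCN/AcOH (1:1), −30 → 0 °C
Reagents that add atoms: none
Why: Hydroxyl-directed triacetoxyborohydride reduction (Saksena–Evans type): the reagent exchanges an acetate for the free C7 hydroxyl and delivers hydride to C8 on the face of the C7–O bond, so the new C8 hydroxyl ends trans to the C7 hydroxyl (the descriptor at C7 changes only through CIP priorities), while the acidic medium spares the base-sensitive β-benzoyloxy ketone and the acylated O6 cannot direct from the other face.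

Step 11
Reactants: 16 triol benzoate
Product: 17 (5S,6S,7R,8S)-2-{2-[3-(benzyloxy)-4-methoxyphenyl]ethyl}-5,6,7,8-tetrahydroxy-5,6,7,8-tetrahydro-4H-chromen-4-one
Conditions: K2CO3 (0.2 equiv), MeOH, 0 °C
Reagents that add atoms: none
Why: Base-catalysed transesterification with methanol removes the secondary benzoate as methyl benzoate without touching any stereocentre.

Step 12
Reactants: 17 O-benzyl tetrol
Product: 18 (5S,6S,7R,8S)-5,6,7,8-tetrahydroxy-2-[2-(3-hydroxy-4-methoxyphenyl)ethyl]-5,6,7,8-tetrahydro-4H-chromen-4-one
Conditions: H2 (1 atm), Pd/C, EtOAc/MeOH, rt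
Reagents that add atoms: none
Why: Hydrogenolysis of the aryl benzyl ether over Pd/C is fast at atmospheric pressure, while the vinylogous-ester double bonds of the pyranone and the four carbinol centres are expected to survive these neutral conditions.

**Compound list**

1 | 1-(2-hydroxy-3,6-dimethoxyphenyl)ethanone | CC(=O)c1c(O)c(OC)ccc1OC | starting material
2 | ethyl acetate | CCOC(C)=O | starting material
3 | 1-(2-hydroxy-3,6-dimethoxyphenyl)butane-1,3-dione | CC(=O)CC(=O)c1c(O)c(OC)ccc1OC | intermediate
4 | 5,8-dimethoxy-2-methyl-4H-chromen-4-one | Cc1cc(=O)c2c(OC)ccc(OC)c2o1 | intermediate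
5 | methanol | CO | starting material
6 | 5,5,8,8-tetramethoxy-2-methyl-5,8-dihydro-4H-chromen-4-one | Cc1cc(=O)c2c(o1)C(OC)(OC)C=CC2(OC)OC | intermediate
7 | [3-(benzyloxy)-4-methoxyphenyl]methanol | COc1ccc(CO)cc1OCc1ccccc1 | starting material
8 | 2-(benzyloxy)-4-(bromomethyl)-1-methoxybenzene | COc1ccc(CBr)cc1OCc1ccccc1 | intermediate
9 | 2-{2-[3-(benzyloxy)-4-methoxyphenyl]ethyl}-5,5,8,8-tetramethoxy-5,8-dihydro-4H-chromen-4-one | COc1ccc(CCc2cc(=O)c3c(o2)C(OC)(OC)C=CC3(OC)OC)cc1OCc1ccccc1 | intermediate
10 | 2-{2-[3-(benzyloxy)-4-methoxyphenyl]ethyl}-8,8-dimethoxy-4H-chromene-4,5(8H)-dione | COc1ccc(CCc2cc(=O)c3c(o2)C(OC)(OC)C=CC3=O)cc1OCc1ccccc1 | intermediate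
11 | (6S,7R)-2-{2-[3-(benzyloxy)-4-methoxyphenyl]ethyl}-6,7-epoxy-8,8-dimethoxy-7,8-dihydro-4H-chromene-4,5(6H)-dione | COc1ccc(CCc2cc(=O)c3c(o2)C(OC)(OC)[C@@H]4O[C@@H]4C3=O)cc1OCc1ccccc1 | intermediate
12 | (5R,6R,7R)-2-{2-[3-(benzyloxy)-4-methoxyphenyl]ethyl}-6,7-epoxy-5-hydroxy-8,8-dimethoxy-5,6,7,8-tetrahydro-4H-chromen-4-one | COc1ccc(CCc2cc(=O)c3c(o2)C(OC)(OC)[C@@H]4O[C@@H]4[C@@H]3O)cc1OCc1ccccc1 | intermediate
13 | (5S,6R,7R)-2-{2-[3-(benzyloxy)-4-methoxyphenyl]ethyl}-6,7-epoxy-8,8-dimethoxy-4-oxo-5,6,7,8-tetrahydro-4H-chromen-5-yl benzoate | COc1ccc(CCc2cc(=O)c3c(o2)C(OC)(OC)[C@@H]4O[C@@H]4[C@H]3OC(=O)c5ccccc5)cc1OCc1ccccc1 | intermediate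
14 | (5S,6S,7R)-2-{2-[3-(benzyloxy)-4-methoxyphenyl]ethyl}-5,7-dihydroxy-8,8-dimethoxy-4-oxo-5,6,7,8-tetrahydro-4H-chromen-6-yl benzoate | COc1ccc(CCc2cc(=O)c3c(o2)C(OC)(OC)[C@H](O)[C@@H](OC(=O)c4ccccc4)[C@H]3O)cc1OCc1ccccc1 | intermediate
15 | (5S,6S,7R)-2-{2-[3-(benzyloxy)-4-methoxyphenyl]ethyl}-5,7-dihydroxy-4,8-dioxo-5,6,7,8-tetrahydro-4H-chromen-6-yl benzoate | COc1ccc(CCc2cc(=O)c3c(o2)C(=O)[C@H](O)[C@@H](OC(=O)c4ccccc4)[C@H]3O)cc1OCc1ccccc1 | intermediate
16 | (5S,6S,7S,8S)-2-{2-[3-(benzyloxy)-4-methoxyphenyl]ethyl}-5,7,8-trihydroxy-4-oxo-5,6,7,8-tetrahydro-4H-chromen-6-yl benzoate | COc1ccc(CCc2cc(=O)c3c(o2)[C@@H](O)[C@H](O)[C@@H](OC(=O)c4ccccc4)[C@H]3O)cc1OCc1ccccc1 | intermediate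
17 | (5S,6S,7R,8S)-2-{2-[3-(benzyloxy)-4-methoxyphenyl]ethyl}-5,6,7,8-tetrahydroxy-5,6,7,8-tetrahydro-4H-chromen-4-one | COc1ccc(CCc2cc(=O)c3c(o2)[C@@H](O)[C@H](O)[C@@H](O)[C@H]3O)cc1OCc1ccccc1 | intermediate
18 | (5S,6S,7R,8S)-5,6,7,8-tetrahydroxy-2-[2-(3-hydroxy-4-methoxyphenyl)ethyl]-5,6,7,8-tetrahydro-4H-chromen-4-one | COc1ccc(CCc2cc(=O)c3c(o2)[C@@H](O)[C@H](O)[C@@H](O)[C@H]3O)cc1O | target

**Count and risks**

Total step count: 12. Longest linear sequence: 11 steps (1 → 18 through steps 1, 2 and 4–12); step 3 is the one-step side branch.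

Steps most likely to fail:

1. Step 9. Once the oxirane has opened, the C8 ketal may resist hydrolysis, because its oxocarbenium ion sits next to the electron-poor C8a. Prolonged acid may then enolise the freshly released α-hydroxy ketone toward C7, which epimerises C7 or expels the C6 benzoate and leads on to aromatisation. The fallback removes the ketal while the oxirane is still closed. It sets out from 12: wet CF3CO2H in CH2Cl2 at 0 °C should hydrolyse the ketal to (5R,6R,7R)-2-{2-[3-(benzyloxy)-4-methoxyphenyl]ethyl}-6,7-epoxy-5-hydroxy-6,7-dihydro-4H-chromene-4,8(5H)-dione F1, whose oxirane has no participating neighbour and is deactivated by the flanking carbonyl. Mitsunobu inversion (PPh3, DIAD, PhCO2H) then gives the trans-benzoate (5S,6R,7R)-2-{2-[3-(benzyloxy)-4-methoxyphenyl]ethyl}-6,7-epoxy-4,8-dioxo-5,6,7,8-tetrahydro-4H-chromen-5-yl benzoate F2. BF3·OEt2 in CH2Cl2 at −40 °C followed by cold aqueous NaHCO3 triggers the same benzoate participation and comes back to the route at 15, which is reduced at once as in step 10. The ring-opened material thus never meets strong aqueous acid.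

2. Step 6. The ion-paired peroxide may discriminate poorly between the two faces of C6=C7 in this particular monoketal, or an uncatalysed background epoxidation may erode the enantiomeric purity. The fallback moves the enantioselective event to the ketone and sets out from 10. Corey–Bakshi–Shibata reduction with the B-methyl oxazaborolidine of (R)-α,α-diphenylprolinol and BH3·SMe2 in toluene at −40 °C (C4a side as the large group) should give (5S)-2-{2-[3-(benzyloxy)-4-methoxyphenyl]ethyl}-5-hydroxy-8,8-dimethoxy-5,8-dihydro-4H-chromen-4-one F3. This dienol is kept base-buffered, since acid would aromatise it by loss of methanol. Hydroxyl-directed epoxidation with VO(acac)2 and t-BuOOH in CH2Cl2 at 0 °C then places the oxirane cis to the hydroxyl and comes back to the route at 12.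

3. Step 2. Methoxide or hydroxide of the electrolyte may open the pyranone by addition at C2, or the acyl-substituted arene may be oxidised so sluggishly that solvent oxidation and over-oxidation of the product dominate. The fallback replaces the anode by a phenol-selective chemical oxidant and sets out from 4. BCl3 in CH2Cl2 (−78 → 0 °C) should cleave only the methyl ether peri to the C4 carbonyl, giving 5-hydroxy-8-methoxy-2-methyl-4H-chromen-4-one F4. Its dianion (2.2 equiv LiN(iPr)2, THF, −78 °C) is benzylated at the 2-methyl carbon with 8 to give 2-{2-[3-(benzyloxy)-4-methoxyphenyl]ethyl}-5-hydroxy-8-methoxy-4H-chromen-4-one F5. PhI(OAc)2 in MeOH at 0 °C oxidises the p-methoxyphenol to the quinone monoketal and comes back to the route at 10; the fully etherified side-chain ring is not attacked by this oxidant.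

**Further compounds**

F1 | step 9 | (5R,6R,7R)-2-{2-[3-(benzyloxy)-4-methoxyphenyl]ethyl}-6,7-epoxy-5-hydroxy-6,7-dihydro-4H-chromene-4,8(5H)-dione | COc1ccc(CCc2cc(=O)c3c(o2)C(=O)[C@@H]4O[C@@H]4[C@@H]3O)cc1OCc1ccccc1
F2 | step 9 | (5S,6R,7R)-2-{2-[3-(benzyloxy)-4-methoxyphenyl]ethyl}-6,7-epoxy-4,8-dioxo-5,6,7,8-tetrahydro-4H-chromen-5-yl benzoate | COc1ccc(CCc2cc(=O)c3c(o2)C(=O)[C@@H]4O[C@@H]4[C@H]3OC(=O)c5ccccc5)cc1OCc1ccccc1
F3 | step 6 | (5S)-2-{2-[3-(benzyloxy)-4-methoxyphenyl]ethyl}-5-hydroxy-8,8-dimethoxy-5,8-dihydro-4H-chromen-4-one | COc1ccc(CCc2cc(=O)c3c(o2)C(OC)(OC)C=C[C@@H]3O)cc1OCc1ccccc1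
F4 | step 2 | 5-hydroxy-8-methoxy-2-methyl-4H-chromen-4-one | Cc1cc(=O)c2c(O)ccc(OC)c2o1
F5 | step 2 | 2-{2-[3-(benzyloxy)-4-methoxyphenyl]ethyl}-5-hydroxy-8-methoxy-4H-chromen-4-one | COc1ccc(CCc2cc(=O)c3c(O)ccc(OC)c3o2)cc1OCc1ccccc1
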